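Retrosynthesis: the polyene is cut at C11=C12 and C11'=C12' (two Horner–Wadsworth–Emmons olefinations around a C10 triene bisphosphonate), the β-half at C8–C9 (Nozaki–Hiyama–Kishi) and at C7–C8 (one-carbon homologation), and last the hydroxy-β-ring at C3–C4 and C5=C6.
Enabling feature: in the β-ring the C3 carbinol is 1,3 to C5, the C5=C6 bond carries one exocyclic carbon (C7), and the quaternary C1 is flanked by two CH2 groups (C2, C6). The ring is therefore acetone (C4, C5, 5-methyl) plus the symmetric 3,3-dimethylpentanedial (C3–C2–C1–C6–C7), joined by an aldol addition and an aldol condensation in one flask.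
Forward: β-ring first, then C7→C8 homologation, C8–C9 union with a C4 vinyl iodide from but-2-yne-1,4-diol that already carries the octenoate, and oxidation to the C15 keto aldehyde. The ε-half C15 aldehyde from (R)-α-ionone is joined to the C10 bisphosphonate, the resulting C25 phosphonate to the C15 keto aldehyde, and desilylation ends the route.
Stereochemistry: C3 from L-proline enamine catalysis, C6' from (R)-α-ionone, C3' from substrate-controlled hydride delivery; C9=C10 from syn-hydrostannation and retentive iododestannylation, the other new double bonds from E-selective olefinations.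

Key step: step 3

Assumption: (R)-α-ionone is used as the purchased single enantiomer; positions are named with carotenoid numbering (unprimed for the hydroxy-β half, primed for the ε half).

Step 1
Reactants: 1 3,3-dimethylglutaric anhydride
Product: 2 3,3-dimethylpentane-1,5-diol
Conditions: LiAlH4, THF, 0 °C to reflux; H2O/aq. NaOH work-up
Reagents that add atoms: none
Why: LiAlH4 reduction of a cyclic anhydride to the diol is standard hydride chemistry and the symmetric product has no stereocentre.

Step 2
Reactants: 2 3,3-dimethylpentane-1,5-diol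
Product: 3 3,3-dimethylpentanedial
Conditions: (COCl)2, DMSO, CH2Cl2, −78 °C; Et3N, −78 °C to 0 °C; used crude
Reagents that add atoms: none
Why: Swern oxidation takes both primary alcohols to the aldehyde level at once, which avoids the lactol and lactone a slower oxidant would give from a 1,5-diol; the dialdehyde cannot close by aldol reaction (four-membered ring).

Step 3
Reactants: 3 3,3-dimethylpentanedial; 4 acetone
Product: 6 (4R)-4-hydroxy-2,6,6-trimethylcyclohex-1-ene-1-carbaldehyde, via acyclic aldol 5 (not isolated)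
Conditions: L-proline (20 mol %), 4 (20 equiv), CHCl3, 4 °C; then acetone evaporated, Bn2NH·CF3CO2H (20 mol %), toluene, 23 °C
Reagents that add atoms: none
Why: The enamine formed from acetone and L-proline adds to one of the two homotopic formyl groups of 3 through the chair-like transition state in which the carboxylic acid hydrogen-bonds the aldehyde oxygen (re-face attack), which makes the C3–C4 bond and sets C3; the (5S)-aldol 5 rests as its six-membered lactol, which shields the second formyl group from a further aldol addition. After the solvent change, dibenzylammonium trifluoroacetate turns the liberated formyl group into its enamine, whose nucleophilic carbon (C6) attacks the methyl ketone (C5) in a 6-(enolexo)-exo-trig aldol, and loss of water from the tertiary aldol through the iminium ion gives the tetrasubstituted C5=C6 bond conjugated with the aldehyde, so the carbocycle is closed by an aldol condensation in a formal [4+2] annulation. The closest known reaction types are the proline-catalysed direct aldol addition of acetone to aliphatic aldehydes and the secondary-ammonium-salt-catalysed cyclodehydration of 7-oxoaldehydes to 2-methylcyclohex-1-ene-1-carbaldehydes. The only new stereocentre (C3) is under catalyst control and is not α to a carbonyl group, so ring closure cannot epimerise it (the descriptor changes from S in 5 to R in 6 only because the CIP priorities change). The step needs donor selectivity in the ring closure (aldehyde enamine onto ketone, not ketone enolate onto aldehyde, which would give an acetylcyclohexene); amine-salt catalysis in place of hydroxide secures this, the other closures being four- or eight-membered, and the weakly acidic room-temperature medium should leave the C3 hydroxyl in place.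

Step 4
Reactants: 6 (4R)-4-hydroxy-2,6,6-trimethylcyclohex-1-ene-1-carbaldehyde
Product: 7 (4R)-4-[(tert-butyldimethylsilyl)oxy]-2,6,6-trimethylcyclohex-1-ene-1-carbaldehyde
Conditions: TBSCl, imidazole, DMF, 0 °C to 23 °C
Reagents that add atoms: tert-butyldimethylsilyl chloride, CC(C)(C)[Si](C)(C)Cl
Why: Standard silylation of a secondary alcohol, done on the crude product to mask the hydroxyl before the ylide, organochromium and oxidation steps.

Step 5
Reactants: 7 (4R)-4-[(tert-butyldimethylsilyl)oxy]-2,6,6-trimethylcyclohex-1-ene-1-carbaldehyde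
Product: 9 2-[(4R)-4-[(tert-butyldimethylsilyl)oxy]-2,6,6-trimethylcyclohex-1-en-1-yl]acetaldehyde, via methyl enol ether 8 (not isolated)
Conditions: Ph3P(CH2OMe)Cl, KN(SiMe3)2, THF, −78 °C to 0 °C; then 1 M HCl, THF, 0 °C
Reagents that add atoms: (methoxymethyl)triphenylphosphonium chloride, COC[P+](c1ccccc1)(c1ccccc1)c1ccccc1.[Cl-]; water, O
Why: Wittig methoxymethylenation followed by acid hydrolysis of the dienyl methyl ether is the classical one-carbon homologation of an aldehyde; protonation at the enol-ether α-carbon (C7) keeps the tetrasubstituted ring double bond in place, and the secondary silyl ether tolerates brief cold dilute acid.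

Step 6
Reactants: 10 but-2-yne-1,4-diol
Product: 11 (2E)-2-(tributylstannyl)but-2-ene-1,4-diol
Conditions: Bu3SnH, PdCl2(PPh3)2 (2 mol %), THF, 23 °C
Reagents that add atoms: tributyltin hydride, CCCC[SnH](CCCC)CCCC
Why: Palladium-catalysed hydrostannation of an alkyne is a syn addition and the symmetric diol poses no regiochemical question, so the two CH2OH groups end cis, as C19 and C11 must be.

Step 7
Reactants: 11 (2E)-2-(tributylstannyl)but-2-ene-1,4-diol
Product: 12 (2E)-4-[(triethylsilyl)oxy]-2-(tributylstannyl)but-2-en-1-ol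
Conditions: TESCl (1.0 equiv), imidazole, CH2Cl2, −78 °C
Reagents that add atoms: chlorotriethylsilane, CC[Si](Cl)(CC)CC
Why: Kinetic monosilylation under steric control: the hydroxyl on the carbon geminal to the Bu3Sn group is shielded, so the remote allylic hydroxyl (the later C11 oxygen) should react first.

Step 8
Reactants: 12 (2E)-4-[(triethylsilyl)oxy]-2-(tributylstannyl)but-2-en-1-ol; 13 (2E)-oct-2-enoic acid
Product: 14 (2E)-4-[(triethylsilyl)oxy]-2-(tributylstannyl)but-2-en-1-yl (2E)-oct-2-enoate
Conditions: DCC, DMAP (10 mol %), CH2Cl2, 0 °C to 23 °C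
Reagents that add atoms: none
Why: Steglich esterification of the remaining primary allylic alcohol with the conjugated acid places the acyl group on the C19 oxygen while the molecule is still small.

Step 9
Reactants: 14 (2E)-4-[(triethylsilyl)oxy]-2-(tributylstannyl)but-2-en-1-yl (2E)-oct-2-enoate
Product: 15 (2E)-2-iodo-4-[(triethylsilyl)oxy]but-2-en-1-yl (2E)-oct-2-enoate
Conditions: I2, NaHCO3, CH2Cl2, 0 °C, dark
Reagents that add atoms: iodine, II
Why: Iododestannylation of an alkenylstannane is an ipso substitution with retention of double-bond geometry; the enoate and the silyl ether are inert to iodine at 0 °C.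

Step 10
Reactants: 9 2-[(4R)-4-[(tert-butyldimethylsilyl)oxy]-2,6,6-trimethylcyclohex-1-en-1-yl]acetaldehyde; 15 (2E)-2-iodo-4-[(triethylsilyl)oxy]but-2-en-1-yl (2E)-oct-2-enoate
Product: 16 (2E)-2-{1-hydroxy-2-[(4R)-4-[(tert-butyldimethylsilyl)oxy]-2,6,6-trimethylcyclohex-1-en-1-yl]ethyl}-4-[(triethylsilyl)oxy]but-2-en-1-yl (2E)-oct-2-enoate (both C8 epimers)
Conditions: CrCl2 (5 equiv), NiCl2 (2 mol %), DMF, 23 °C
Reagents that add atoms: none
Why: Nozaki–Hiyama–Kishi reaction: the alkenylchromium species formed under NiCl2 catalysis keeps the alkene geometry, is not basic enough to enolise the β,γ-unsaturated aldehyde and is covalent enough to leave the esters and the allylic carboxylate alone; both C8 epimers are acceptable because C8 becomes a ketone in step 11.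

Step 11
Reactants: 16 the C8 carbinol from step 10
Product: 17 (2E)-4-oxo-2-{[(4R)-4-[(tert-butyldimethylsilyl)oxy]-2,6,6-trimethylcyclohex-1-en-1-yl]acetyl}but-2-en-1-yl (2E)-oct-2-enoate
Conditions: (COCl)2, DMSO, CH2Cl2, −78 °C to −40 °C; Et3N, −78 °C to 0 °C
Reagents that add atoms: none
Why: Swern oxidation converts the secondary allylic alcohol into the ketone and in the same operation turns the primary triethylsilyl ether directly into the aldehyde (a known behaviour of primary TES ethers under Swern conditions), while the secondary TBS ether stays and the C9=C10 geometry (acyl trans to formyl) is kept.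

Step 12
Reactants: 18 (R)-α-ionone
Product: 19 (2E,4E)-3-methyl-5-[(1R)-2,6,6-trimethylcyclohex-2-en-1-yl]penta-2,4-dienenitrile
Conditions: (EtO)2P(O)CH2CN, NaH, THF, 0 °C to 23 °C; minor (2Z) isomer removed by chromatography
Reagents that add atoms: diethyl (cyanomethyl)phosphonate, CCOP(=O)(CC#N)OCC
Why: Horner–Wadsworth–Emmons olefination of the methyl ketone gives mainly the (2E)-dienenitrile, and the stabilised phosphonate anion is too weak a base to deprotonate the γ-position, so the ring stereocentre should be retained.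

Step 13
Reactants: 19 (2E,4E)-3-methyl-5-[(1R)-2,6,6-trimethylcyclohex-2-en-1-yl]penta-2,4-dienenitrile
Product: 20 (2E,4E)-3-methyl-5-[(1R)-2,6,6-trimethyl-4-oxocyclohex-2-en-1-yl]penta-2,4-dienenitrile
Conditions: t-BuOOH (70 % aq.), Rh2(cap)4 (cap = caprolactamate, 1 mol %), NaHCO3, 1,2-dichloroethane, 40 °C
Reagents that add atoms: tert-butyl hydroperoxide, CC(C)(C)OO
Why: Rh2(cap)4-catalysed allylic oxidation with t-BuOOH converts the ring CH2 next to the trisubstituted ring alkene into the enone carbonyl; the competing tertiary allylic CH is shielded by the gem-dimethyl group, the ring methyl and the side chain, and the near-neutral medium should not epimerise the γ-stereocentre.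

Step 14
Reactants: 20 (2E,4E)-3-methyl-5-[(1R)-2,6,6-trimethyl-4-oxocyclohex-2-en-1-yl]penta-2,4-dienenitrile
Product: 21 (2E,4E)-5-[(1R,4R)-4-hydroxy-2,6,6-trimethylcyclohex-2-en-1-yl]-3-methylpenta-2,4-dienenitrile
Conditions: LiBH(s-Bu)3, THF, −78 °C; then H2O, 0 °C
Reagents that add atoms: none
Why: 1,2-Reduction of a β,β-disubstituted cyclohexenone by a bulky hydride: A(1,2) strain with the ring methyl holds the side chain pseudoaxial, the axial methyl of the gem-dimethyl carbon then shields the opposite face, and hydride should enter from the face of the chain to give the alcohol trans to the chain, (1R,4R).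

Step 15
Reactants: 21 (2E,4E)-5-[(1R,4R)-4-hydroxy-2,6,6-trimethylcyclohex-2-en-1-yl]-3-methylpenta-2,4-dienenitrile
Product: 22 (2E,4E)-5-[(1R,4R)-4-[(tert-butyldimethylsilyl)oxy]-2,6,6-trimethylcyclohex-2-en-1-yl]-3-methylpenta-2,4-dienenitrile
Conditions: TBSCl, imidazole, DMF, 23 °C
Reagents that add atoms: tert-butyldimethylsilyl chloride, CC(C)(C)[Si](C)(C)Cl
Why: Standard silylation of the allylic alcohol, so that no alkoxide competes with the phosphonate anions of steps 19 and 20.

Step 16
Reactants: 22 the silylated dienenitrile from step 15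
Product: 23 (2E,4E)-5-[(1R,4R)-4-[(tert-butyldimethylsilyl)oxy]-2,6,6-trimethylcyclohex-2-en-1-yl]-3-methylpenta-2,4-dienal
Conditions: i-Bu2AlH, toluene, −78 °C; then wet silica gel/dilute aq. AcOH, 0 °C
Reagents that add atoms: water, O
Why: Partial reduction of the conjugated nitrile by i-Bu2AlH stops at the N-aluminoimine, which is hydrolysed to the dienal on mild acidic work-up; the allylic silyl ether and the diene geometry should be unaffected.

Step 17
Reactants: 24 (2E,4E,6E)-2,7-dimethylocta-2,4,6-trienedial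
Product: 25 (2E,4E,6E)-2,7-dimethylocta-2,4,6-triene-1,8-diol
Conditions: NaBH4, MeOH/THF, 0 °C
Reagents that add atoms: none
Why: NaBH4 reduces the two conjugated aldehyde groups by 1,2-addition without touching the triene.

Step 18
Reactants: 25 (2E,4E,6E)-2,7-dimethylocta-2,4,6-triene-1,8-diol
Product: 26 tetraethyl [(2E,4E,6E)-2,7-dimethylocta-2,4,6-triene-1,8-diyl]bis(phosphonate)
Conditions: ZnI2, P(OEt)3, toluene, 80 °C
Reagents that add atoms: triethyl phosphite, CCOP(OCC)OCC
Why: ZnI2-mediated direct conversion of allylic alcohols into diethyl phosphonates with triethyl phosphite is an Arbuzov-type reaction through the allylic iodide; substitution at the chain termini keeps the fully conjugated all-E triene.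

Step 19
Reactants: 23 the ε-half C15 dienal from step 16; 26 the C10 bisphosphonate from step 18
Product: 27 diethyl [(2E,4E,6E,8E,10E,12E)-13-[(1R,4R)-4-[(tert-butyldimethylsilyl)oxy]-2,6,6-trimethylcyclohex-2-en-1-yl]-2,7,11-trimethyltrideca-2,4,6,8,10,12-hexaen-1-yl]phosphonate
Conditions: 26 (3 equiv), NaN(SiMe3)2 (2.5 equiv), THF, −78 °C; 23 added slowly; to 0 °C, dark
Reagents that add atoms: none
Why: Horner–Wadsworth–Emmons olefination with an allylic phosphonate anion is E-selective (C11'=C12'); excess bisphosphonate and slow addition of the aldehyde ensure that only one phosphonate terminus reacts.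

Step 20
Reactants: 17 the C15 keto aldehyde from step 11; 27 the C25 phosphonate from step 19
Product: 28 (3R,3'R,6'R)-3,3'-bis[(tert-butyldimethylsilyl)oxy]-8-oxo-7,8-dihydro-β,ε-caroten-19-yl (2E)-oct-2-enoate
Conditions: 27, NaN(SiMe3)2 (1.05 equiv), THF, −78 °C; then 17; to 0 °C, dark, argon
Reagents that add atoms: none
Why: Horner–Wadsworth–Emmons olefination: the polyenyl phosphonate anion adds to the unhindered, highly electrophilic formyl group much faster than to the ketone and gives the E C11=C12 bond; adding 17 to the preformed anion at −78 °C limits enolisation at C7 and attack on the allylic ester.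

Step 21
Reactants: 28 the bis-silyl ether from step 20
Product: 29 (3R,3'R,6'R)-3,3'-dihydroxy-8-oxo-7,8-dihydro-β,ε-caroten-19-yl (2E)-oct-2-enoate (siphonaxanthin 19-[(2E)-oct-2-enoate], CNP0344057.1)
Conditions: HF·pyridine, pyridine, THF, 0 °C to 23 °C, dark
Reagents that add atoms: none
Why: Buffered fluoride cleavage of the two secondary silyl ethers; excess pyridine keeps the medium from ionising the allylic C3' alcohol, and the conditions are not nucleophilic enough to displace the allylic ester or add to the enone.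

Compound list
1 | 3,3-dimethylglutaric anhydride (4,4-dimethyloxane-2,6-dione) | CC1(C)CC(=O)OC(=O)C1 | starting material
2 | 3,3-dimethylpentane-1,5-diol | OCCC(C)(C)CCO | intermediate
3 | 3,3-dimethylpentanedial | O=CCC(C)(C)CC=O | intermediate
4 | acetone | CC(C)=O | starting material
5 | (5S)-5-hydroxy-3,3-dimethyl-7-oxooctanal (acyclic aldol, rests as its lactol; not isolated) | CC(=O)C[C@@H](O)CC(C)(C)CC=O | intermediate
6 | (4R)-4-hydroxy-2,6,6-trimethylcyclohex-1-ene-1-carbaldehyde | O=CC1=C(C)C[C@@H](O)CC1(C)C | intermediate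
7 | (4R)-4-[(tert-butyldimethylsilyl)oxy]-2,6,6-trimethylcyclohex-1-ene-1-carbaldehyde | O=CC1=C(C)C[C@@H](O[Si](C)(C)C(C)(C)C)CC1(C)C | intermediate
8 | tert-butyl{[(1R)-4-(2-methoxyethenyl)-3,5,5-trimethylcyclohex-3-en-1-yl]oxy}dimethylsilane (methyl enol ether, E/Z mixture; not isolated) | COC=CC1=C(C)C[C@@H](O[Si](C)(C)C(C)(C)C)CC1(C)C | intermediate
9 | 2-[(4R)-4-[(tert-butyldimethylsilyl)oxy]-2,6,6-trimethylcyclohex-1-en-1-yl]acetaldehyde | O=CCC1=C(C)C[C@@H](O[Si](C)(C)C(C)(C)C)CC1(C)C | intermediate
10 | but-2-yne-1,4-diol | OCC#CCO | starting material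
11 | (2E)-2-(tributylstannyl)but-2-ene-1,4-diol | OC/C=C(\CO)[Sn](CCCC)(CCCC)CCCC | intermediate
12 | (2E)-4-[(triethylsilyl)oxy]-2-(tributylstannyl)but-2-en-1-ol | CC[Si](CC)(CC)OC/C=C(\CO)[Sn](CCCC)(CCCC)CCCC | intermediate
13 | (2E)-oct-2-enoic acid | CCCCC/C=C/C(=O)O | starting material
14 | (2E)-4-[(triethylsilyl)oxy]-2-(tributylstannyl)but-2-en-1-yl (2E)-oct-2-enoate | CCCCC/C=C/C(=O)OC/C(=C\CO[Si](CC)(CC)CC)[Sn](CCCC)(CCCC)CCCC | intermediate
15 | (2E)-2-iodo-4-[(triethylsilyl)oxy]but-2-en-1-yl (2E)-oct-2-enoate | CCCCC/C=C/C(=O)OC/C(I)=C\CO[Si](CC)(CC)CC | intermediate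
16 | (2E)-2-{1-hydroxy-2-[(4R)-4-[(tert-butyldimethylsilyl)oxy]-2,6,6-trimethylcyclohex-1-en-1-yl]ethyl}-4-[(triethylsilyl)oxy]but-2-en-1-yl (2E)-oct-2-enoate (both C8 epimers) | CCCCC/C=C/C(=O)OC/C(=C\CO[Si](CC)(CC)CC)C(O)CC1=C(C)C[C@@H](O[Si](C)(C)C(C)(C)C)CC1(C)C | intermediate
17 | (2E)-4-oxo-2-{[(4R)-4-[(tert-butyldimethylsilyl)oxy]-2,6,6-trimethylcyclohex-1-en-1-yl]acetyl}but-2-en-1-yl (2E)-oct-2-enoate | CCCCC/C=C/C(=O)OC/C(=C\C=O)C(=O)CC1=C(C)C[C@@H](O[Si](C)(C)C(C)(C)C)CC1(C)C | intermediate
18 | (R)-α-ionone, (3E)-4-[(1R)-2,6,6-trimethylcyclohex-2-en-1-yl]but-3-en-2-one | CC(=O)/C=C/[C@H]1C(C)=CCCC1(C)C | starting material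
19 | (2E,4E)-3-methyl-5-[(1R)-2,6,6-trimethylcyclohex-2-en-1-yl]penta-2,4-dienenitrile | N#C/C=C(C)/C=C/[C@H]1C(C)=CCCC1(C)C | intermediate
20 | (2E,4E)-3-methyl-5-[(1R)-2,6,6-trimethyl-4-oxocyclohex-2-en-1-yl]penta-2,4-dienenitrile | N#C/C=C(C)/C=C/[C@H]1C(C)=CC(=O)CC1(C)C | intermediate
21 | (2E,4E)-5-[(1R,4R)-4-hydroxy-2,6,6-trimethylcyclohex-2-en-1-yl]-3-methylpenta-2,4-dienenitrile | N#C/C=C(C)/C=C/[C@H]1C(C)=C[C@H](O)CC1(C)C | intermediate
22 | (2E,4E)-5-[(1R,4R)-4-[(tert-butyldimethylsilyl)oxy]-2,6,6-trimethylcyclohex-2-en-1-yl]-3-methylpenta-2,4-dienenitrile | N#C/C=C(C)/C=C/[C@H]1C(C)=C[C@H](O[Si](C)(C)C(C)(C)C)CC1(C)C | intermediate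
23 | (2E,4E)-5-[(1R,4R)-4-[(tert-butyldimethylsilyl)oxy]-2,6,6-trimethylcyclohex-2-en-1-yl]-3-methylpenta-2,4-dienal | O=C/C=C(C)/C=C/[C@H]1C(C)=C[C@H](O[Si](C)(C)C(C)(C)C)CC1(C)C | intermediate
24 | (2E,4E,6E)-2,7-dimethylocta-2,4,6-trienedial | O=C/C(C)=C/C=C/C=C(C)/C=O | starting material
25 | (2E,4E,6E)-2,7-dimethylocta-2,4,6-triene-1,8-diol | OC/C(C)=C/C=C/C=C(C)/CO | intermediate
26 | tetraethyl [(2E,4E,6E)-2,7-dimethylocta-2,4,6-triene-1,8-diyl]bis(phosphonate) | CCOP(=O)(OCC)C/C(C)=C/C=C/C=C(C)/CP(=O)(OCC)OCC | intermediate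
27 | diethyl [(2E,4E,6E,8E,10E,12E)-13-[(1R,4R)-4-[(tert-butyldimethylsilyl)oxy]-2,6,6-trimethylcyclohex-2-en-1-yl]-2,7,11-trimethyltrideca-2,4,6,8,10,12-hexaen-1-yl]phosphonate | CCOP(=O)(OCC)C/C(C)=C/C=C/C=C(C)/C=C/C=C(C)/C=C/[C@H]1C(C)=C[C@H](O[Si](C)(C)C(C)(C)C)CC1(C)C | intermediate
28 | (3R,3'R,6'R)-3,3'-bis[(tert-butyldimethylsilyl)oxy]-8-oxo-7,8-dihydro-β,ε-caroten-19-yl (2E)-oct-2-enoate | CCCCC/C=C/C(=O)OC\C(=C/C=C/C(C)=C/C=C/C=C(C)/C=C/C=C(C)/C=C/[C@H]1C(C)=C[C@H](O[Si](C)(C)C(C)(C)C)CC1(C)C)C(=O)CC1=C(C)C[C@@H](O[Si](C)(C)C(C)(C)C)CC1(C)C | intermediate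
29 | (3R,3'R,6'R)-3,3'-dihydroxy-8-oxo-7,8-dihydro-β,ε-caroten-19-yl (2E)-oct-2-enoate | CCCCC/C=C/C(=O)OC\C(=C/C=C/C(C)=C/C=C/C=C(C)/C=C/C=C(C)/C=C/[C@H]1C(C)=C[C@H](O)CC1(C)C)C(=O)CC1=C(C)C[C@@H](O)CC1(C)C | target

Total step count: 21. Longest linear sequence: 9 steps (steps 1, 2, 3, 4, 5, 10, 11, 20, 21).

Steps most likely to fail

Step 3. What may go wrong: erosion of enantiomeric purity through reversible aldol addition, dehydration of the β-hydroxy ketone before the ring closes, or vinylogous loss of water from the product. The fallback sets out from 3 and comes back at 5, and so at 6. Asymmetric methallylboration of one formyl group of 3 with the B-methallyldiisopinocampheylborane derived from (−)-α-pinene (the enantiomer expected to add to the re face; Et2O, −78 °C, ethanolamine work-up) should give, under reagent control, (5R)-5-hydroxy-3,3,7-trimethyloct-7-enal F1, which rests as its lactol. Ozonolysis of the 1,1-disubstituted alkene (O3, CH2Cl2, −78 °C; Me2S) then gives 5, which is closed with Bn2NH·CF3CO2H as in the second stage of step 3.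

Step 20. What may go wrong: deprotonation at C7 of the keto aldehyde by the basic phosphonate anion, conjugate addition to the ene-dicarbonyl unit, or displacement of the allylic carboxylate. The fallback sets out from 15 and comes back at 28; it changes the order of bond formation so that the keto aldehyde never meets a carbanion. Swern treatment of 15 should give (2E)-2-iodo-4-oxobut-2-en-1-yl (2E)-oct-2-enoate F2. Horner–Wadsworth–Emmons olefination of F2 with the anion of 27 (NaN(SiMe3)2, THF, −78 °C) should give the polyenyl iodide (2E,4E,6E,8E,10E,12E,14E,16E)-17-[(1R,4R)-4-[(tert-butyldimethylsilyl)oxy]-2,6,6-trimethylcyclohex-2-en-1-yl]-2-iodo-6,11,15-trimethylheptadeca-2,4,6,8,10,12,14,16-octaen-1-yl (2E)-oct-2-enoate F3. Nozaki–Hiyama–Kishi coupling of F3 with 9 (CrCl2, NiCl2 cat., DMF) should give the carbinol (3R,3'R,6'R)-3,3'-bis[(tert-butyldimethylsilyl)oxy]-8-hydroxy-7,8-dihydro-β,ε-caroten-19-yl (2E)-oct-2-enoate F4, and oxidation of this allylic alcohol with MnO2 (CH2Cl2) returns to 28.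

Step 14. What may go wrong: hydride delivery from the face opposite to the side chain, giving the cis alcohol partly or mainly. The fallback sets out from 20 and comes back at 21. Reduction of 20 with NaBH4/CeCl3 (MeOH, −78 °C) and chromatographic separation supplies the cis epimer (2E,4E)-5-[(1R,4S)-4-hydroxy-2,6,6-trimethylcyclohex-2-en-1-yl]-3-methylpenta-2,4-dienenitrile F5. Mitsunobu reaction (PhCO2H, PPh3, DIAD, THF, 0 °C) inverts the carbinol centre by SN2 displacement to (2E,4E)-5-[(1R,4R)-4-(benzoyloxy)-2,6,6-trimethylcyclohex-2-en-1-yl]-3-methylpenta-2,4-dienenitrile F6, and methanolysis (K2CO3, MeOH) returns to 21.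

Further compounds
F1 | step 3 | (5R)-5-hydroxy-3,3,7-trimethyloct-7-enal | CC(=C)C[C@@H](O)CC(C)(C)CC=O
F2 | step 20 | (2E)-2-iodo-4-oxobut-2-en-1-yl (2E)-oct-2-enoate | CCCCC/C=C/C(=O)OC/C(I)=C\C=O
F3 | step 20 | (2E,4E,6E,8E,10E,12E,14E,16E)-17-[(1R,4R)-4-[(tert-butyldimethylsilyl)oxy]-2,6,6-trimethylcyclohex-2-en-1-yl]-2-iodo-6,11,15-trimethylheptadeca-2,4,6,8,10,12,14,16-octaen-1-yl (2E)-oct-2-enoate | CCCCC/C=C/C(=O)OC\C(I)=C/C=C/C(C)=C/C=C/C=C(C)/C=C/C=C(C)/C=C/[C@H]1C(C)=C[C@H](O[Si](C)(C)C(C)(C)C)CC1(C)C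
F4 | step 20 | (3R,3'R,6'R)-3,3'-bis[(tert-butyldimethylsilyl)oxy]-8-hydroxy-7,8-dihydro-β,ε-caroten-19-yl (2E)-oct-2-enoate (both C8 epimers) | CCCCC/C=C/C(=O)OC\C(=C/C=C/C(C)=C/C=C/C=C(C)/C=C/C=C(C)/C=C/[C@H]1C(C)=C[C@H](O[Si](C)(C)C(C)(C)C)CC1(C)C)C(O)CC1=C(C)C[C@@H](O[Si](C)(C)C(C)(C)C)CC1(C)C
F5 | step 14 | (2E,4E)-5-[(1R,4S)-4-hydroxy-2,6,6-trimethylcyclohex-2-en-1-yl]-3-methylpenta-2,4-dienenitrile | N#C/C=C(C)/C=C/[C@H]1C(C)=C[C@@H](O)CC1(C)C
F6 | step 14 | (2E,4E)-5-[(1R,4R)-4-(benzoyloxy)-2,6,6-trimethylcyclohex-2-en-1-yl]-3-methylpenta-2,4-dienenitrile | N#C/C=C(C)/C=C/[C@H]1C(C)=C[C@H](OC(=O)c2ccccc2)CC1(C)C
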